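## Structural features

The target is a C15 framework of two carbocycles joined by one bond: a cyclopentane (C1 = CMe2, C2 = CHBr, C3 = CH2, C4 = CHOH, C5 = CMe) is attached through C5 to C1' of a cyclohexane (C1' = C–OH, C2'/C3'/C6' = CH2, C4' = CMeCl, C5' = CHBr). C1, C5 and C1' are three contiguous fully substituted carbons, and C5 is an all-carbon quaternary stereocentre wedged between the gem-dimethyl carbon and the tertiary carbinol. On the five-membered ring the C2 bromine, the C4 hydroxyl and the C5–C1' bond lie on one face and the C5 methyl on the other; on the six-membered ring the C1' hydroxyl and the C4' chlorine are cis (1,4) and the C5' bromine is trans to both, so the vicinal halogens are trans with chlorine on the tertiary carbon. The six stereocentres therefore form two triads, C2/C4/C5 and C1'/C4'/C5', that communicate only across the C5–C1' bond. Sensitive features are the tertiary chloride (elimination, or displacement by the cis C1' hydroxyl to give a 1,4-bridged ether), the neopentyl secondary bromide at C2 (methyl shift on ionisation), the tertiary alcohol, and the C4/C1' 1,3-diol, which can fragment if C1' becomes cationic. The real difficulties are the congested C1–C5–C1' array, the C2 bromine on the more hindered face next to a quaternary carbon, and the remote relationship between C1' and the halogenated C4'/C5' pair. The key step uses the fact that ring C1'–C6', with an oxygen and a carbon substituent on C1' and a methyl-bearing C4' para to it, is the retron of a Diels–Alder adduct of a 2-methyl diene and an α-oxygenated acrylate: one cycloaddition supplies the six ring carbons, the C1' oxygen, a C4'=C5' alkene for later halogenation and a carbonyl carbon that becomes C5.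

## Logic of the disconnections

30 ⇒ 28. The C4'–Cl bond is cut and the C4'–O bond to the C1' oxygen is restored. The cis OH/Cl, trans Br pattern is exactly what anti opening of a bromonium ion generated from the bridged ether would give. This removes the labile tertiary chloride and masks the tertiary alcohol. The forward step must cleave C4'–O and not C1'–O, and chloride must enter anti to bromine.

28 ⇒ 26 (through 27). The C2–Br bond is cut to a C2–O bond of opposite configuration. The gain is a 1,3-anti diol that a directed reduction can make. The demand is an SN2 inversion at a neopentyl carbon on the more hindered face, and activation of the C2 hydroxyl in the presence of the C4 hydroxyl.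

26 ⇒ 25. The C2–H bond is cut to a C2 ketone. The C4 hydroxyl is then the only stereocontrol element needed, but the hydride must be delivered intramolecularly from the C4 oxygen.

25 ⇒ 24. The C3–C4 bond is cut (retro-aldol). The ring opens to a keto aldehyde in which only C3 can enolise and only C4 can accept. The forward step must place the C4 hydroxyl cis to C1'.

24 ⇒ 22 ⇒ 20 (through 23 and 21). The C4 aldehyde is traced to a propenyl group, and the C2–C3 bond is cut to a carboxylic acid. The gain is an acid with a γ,δ-alkene, the retron of a Claisen rearrangement. The demands are that the ring alkene is masked during ozonolysis and that methyl addition stops at the ketone.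

20 ⇒ 17 (through 18 and 19). The C1–C5 bond between the two quaternary carbons is cut by a retro-Ireland–Claisen step. The C5 stereocentre is exchanged for a secondary carbinol and an E trisubstituted alkene, which are far easier to control. The forward step needs a chair transition state and must tolerate the congestion.

17 ⇒ 15 + 16, and 15 ⇒ 14. The ester C–O bond and the carbinol C–H bond are cut. This leaves a methyl enone whose reduction must be reagent-controlled, because the existing stereocentres are too far away to help.

14 ⇒ 12 ⇒ 10 + 11 (through 13). The ketone C–CH3 bond and the C5=C4 alkene are cut. The gain is a methyl ketone whose carbonyl carbon is C5. The olefination must be E-selective on a ketone flanked by a fully substituted carbon.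

10 ⇒ 9. The C4'–O and C5'–Br bonds are cut (retro-bromoetherification). One step therefore has to set C4' and C5' from C1' and protect both the hydroxyl and the alkene.

9 ⇒ 7 (through 8). The C5–CH3 bond is cut and the acetal is restored. The forward step must add one methyl only and release the auxiliary without touching C1'.

7 ⇒ 5 + 6. The C2'–C3' and C1'–C6' bonds are cut (retro-Diels–Alder). The whole cyclohexane is reduced to a diene and an alkene. The forward step needs para regioselectivity and attack on one face of the alkene.

5 ⇒ 4 ⇒ 3 ⇒ 1 + 2. The exocyclic alkene is traced to HBr elimination, the C–Br bond to radical bromination, and the acetal to condensation of the two starting materials. The single stereocentre of 1 must be relayed to the acetal carbon of 3 before it is itself destroyed.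

## Other disconnections considered

Alternative 1: The cyclopentane is opened at C2–C3 and the resulting keto aldehyde is folded back into the ring alkene of a 1-methylcyclobutene, A1. In the forward direction ozonolysis of A1 (O3, then Me2S) would unveil a methyl ketone at C4 and an aldehyde at C2, and mild base would close the C2–C3 bond by aldol addition to give hydroxy cyclopentanone A2.
- In its favour: C1 and C5 are already bonded in the four-membered ring, so the hardest C–C bond is not the task of the key step, and the aldol has only one possible course.
- Better than the chosen plan: the carbonyl of A2 sits at C4. The C4 hydroxyl could therefore be made last by hydride attack from the methyl face, and the C2 hydroxyl could be inverted to bromide with no second free hydroxyl present. In the chosen plan C4 must be controlled in the aldol (25) and C2 must be activated selectively (26).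
- Against it here: the cyclohexane of A1 and A2 is a symmetrical ketal, so C1' is not yet a stereocentre. The C4' methyl, the alkene position and the whole C1'/C4'/C5' triad would have to be created late by telling apart two equivalent methylene arms relative to a distant C5, and nothing in A2 controls this. An enantioselective entry to A1 is also needed.
- Comparison: the aldol is mechanistically the same kind as step 14 (equal), the C2 inversion is the same neopentyl problem (equal), and the step count for the cyclopentane is similar. The chosen plan settles the remote C1'/alkene relationship in the cycloaddition; this alternative leaves it open.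

Alternative 2: The C1–C5 and C1'–O bonds are cut together. In the forward direction Et2SBr·SbCl5Br would add Br+ to the prenyl alkene of the acyclic tert-butyl carbonate A3; C5 of the tetrasubstituted C5=C1' alkene would attack C1, and the carbonate carbonyl oxygen would trap the C1' cation with loss of the tert-butyl group, giving the bromocyclopentane-fused cyclic carbonate A4.
- Better than the chosen plan: the C2 bromine is installed directly, with its configuration tied to C5 through a chair-like cyclisation, and both quaternary carbons and the C1'–O bond are made in the same step. This avoids the late substitution at C2 entirely and is shorter for the cyclopentane.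
- Against it here: the face of bromonium formation must be relayed from the single C4 stereocentre. The carbonate can capture the bromonium ion directly to form a six-membered bromo carbonate without C–C bond formation. Five-membered cation–olefin closures onto a hindered tetrasubstituted alkene compete poorly with proton loss.
- Structure: as in Alternative 1 the cyclohexane is a symmetrical ketal, so the C1'/C4'/C5' triad is still unsolved after A4.
- Comparison: the cationic cascade is less predictable than the pericyclic and enolate steps of the chosen plan. The saving in steps on the cyclopentane would be spent on a late desymmetrisation of the cyclohexane.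

Alternative 3: The C4'=C5' alkene is cut. In the forward direction second-generation Grubbs catalyst would join the allyl and 3-methylbut-3-enyl arms on C1' of diene A5 and close the cyclohexene of A6.
- In its favour: ring-closing metathesis to a trisubstituted cyclohexene is dependable and tolerates free hydroxyls and alkyl bromides; on reliability of the ring-forming step it is at least the equal of a thermal cycloaddition with a polymerisable dienophile.
- Better than the chosen plan: the finished bromocyclopentane is carried in, and C1' is set directly against C4/C5 by chelation when the second arm is added. The stereochemical relay across C5–C1' is one step, where the chosen plan needs an auxiliary, a reagent-controlled reduction and a sigmatropic transfer.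
- Equal: treatment of A6 with NBS would give 28, so the endgame would be shared.
- Against it here: two successive additions to a carbonyl on the neopentyl quaternary C5 invite enolisation and retro-aldol cleavage. Chelation control between two similar unsaturated chains is uncertain. The enantiopure bromocyclopentane fragment with C2, C4 and C5 in place is itself the hard part of the molecule and is only moved elsewhere.
- Direct bromochlorination of A6 is mismatched: the target carries both halogens equatorial in its preferred chair, whereas trans-diaxial opening would deliver the other diastereomer, and the free C1' hydroxyl would intercept the bromonium ion anyway.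
- Comparison: the chosen plan fixes the absolute configuration of C1' and the alkene position in one cycloaddition of established facial bias and builds the cyclopentane on that carbon.

Key step: step 4

Remark: locants C1–C5 and C1'–C6' of the target are kept for all intermediates; Bic stands for (1R,3S,4S)-3-bromo-4-methyl-7-oxabicyclo[2.2.1]heptan-1-yl (C1' = bridgehead bearing the side chain, C4' = methyl bridgehead, C5' = CHBr); 11 and 16 are taken as purchased; the (S)-alkene 5 adding on the face anti to tert-butyl leads to the (5R) spiro centre, which is (R)-C1' of the target, so the key-step structures need no correction.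

## Route

Step 1
Reactants: 1 (S)-lactic acid; 2 pivalaldehyde
Product: 3 (2S,5S)-2-tert-butyl-5-methyl-1,3-dioxolan-4-one (cis)
Conditions: p-TsOH·H2O (cat.), H2SO4 (cat.), pentane, reflux, Dean–Stark; crystallisation from pentane/Et2O, −78 °C
Reagents that add atoms: none
Why: Acid-catalysed acetalisation of an α-hydroxy acid with removal of water; the cis acetal is the favoured isomer and is purified by low-temperature crystallisation, so the lactic acid stereocentre is copied onto the acetal carbon.

Step 2
Reactants: 3 (2S,5S)-2-tert-butyl-5-methyl-1,3-dioxolan-4-one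
Product: 4 (2R,5R)-5-bromo-2-tert-butyl-5-methyl-1,3-dioxolan-4-one (Br trans to tert-butyl)
Conditions: NBS, AIBN (cat.), cyclohexane, reflux
Reagents that add atoms: N-bromosuccinimide, O=C1CCC(=O)N1Br
Why: Wohl–Ziegler radical bromination at C5–H, which is activated by the ring oxygen and the carbonyl (captodative radical); the acetal carbon is untouched (its descriptor changes only because of CIP priorities) and the C5 configuration is irrelevant because it is destroyed in step 3.

Step 3
Reactants: 4 (2R,5R)-5-bromo-2-tert-butyl-5-methyl-1,3-dioxolan-4-one
Product: 5 (S)-2-tert-butyl-5-methylene-1,3-dioxolan-4-one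
Conditions: Et3N, Et2O, 0 °C → rt
Reagents that add atoms: none
Why: E2 dehydrobromination toward the only β-hydrogens (the methyl group) gives the exocyclic alkene; the mild amine base leaves the acetal stereocentre intact.

Step 4
Reactants: 5 (S)-2-tert-butyl-5-methylene-1,3-dioxolan-4-one; 6 isoprene
Product: 7 (2S,5R)-2-tert-butyl-8-methyl-1,3-dioxaspiro[4.5]dec-7-en-4-one
Conditions: 6 (5 equiv), BHT (cat.), toluene, sealed tube, 70 °C
Reagents that add atoms: none
Why: Concerted, asynchronous normal-electron-demand [4+2] cycloaddition of the s-cis diene with the captodative exocyclic alkene (lactone carbonyl as acceptor, acetal oxygen as donor); the closest known reaction type is the Diels–Alder reaction of chiral 5-methylene-1,3-dioxolan-4-ones and of α-acyloxyacrylates with simple dienes. The cyclohexene is closed by the cycloaddition itself: C2'–C3' and C1'–C6' form in one suprafacial event, giving a six-membered ring spiro-fused to the dioxolanone, with no separate cyclisation. The only new stereocentre is the spiro carbon C1'; the tert-butyl group on the acetal carbon covers one face of the nearly planar dioxolanone, so the diene should add to the other face and give the (5R) centre, which is (R)-C1' of the target. Because the diene has no terminal substituent, endo or exo orientation creates no further stereocentre. Para regioselectivity is needed and comes from the 2-methyl group, which makes C1 of the diene the more nucleophilic terminus; it pairs with the unsubstituted CH2 terminus of the dienophile, which carries the larger LUMO coefficient. BHT suppresses radical polymerisation of the dienophile, and Lewis acids are avoided because they could open and epimerise the acetal. Any meta isomer would be removed by chromatography or crystallisation.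

Step 5
Reactants: 7 (2S,5R)-2-tert-butyl-8-methyl-1,3-dioxaspiro[4.5]dec-7-en-4-one
Product: 9 (R)-1-(1-hydroxy-4-methylcyclohex-3-en-1-yl)ethan-1-one, via lithium hemiketal alkoxide 8 (not isolated)
Conditions: MeLi (1.1 equiv), THF, −78 °C; AcOH, −78 °C → rt
Reagents that add atoms: methyllithium, [Li]C
Why: Addition of MeLi to the lactone carbonyl gives a tetrahedral lithium alkoxide that should persist at −78 °C, so a second addition is avoided; acidic quench collapses it to the methyl ketone and releases the auxiliary as pivalaldehyde, with C1' untouched.

Step 6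
Reactants: 9 (R)-1-(1-hydroxy-4-methylcyclohex-3-en-1-yl)ethan-1-one
Product: 10 1-Bic-ethan-1-one
Conditions: NBS, CH2Cl2, 0 °C, dark
Reagents that add atoms: N-bromosuccinimide, O=C1CCC(=O)N1Br
Why: Bromoetherification: Br+ adds reversibly to C4'=C5' and the tertiary hydroxyl opens the bromonium ion at the tertiary carbon C4' across the ring through a boat conformer, which is possible only when bromine is on the face opposite to the oxygen. C1' therefore sets both C4' (S) and C5' (S), and the hydroxyl and the alkene are masked together in a rigid bicycle whose bromide has no anti β-hydrogen and a blocked backside.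

Step 7
Reactants: 10 1-Bic-ethan-1-one; 11 diethyl {2-[methoxy(methyl)amino]-2-oxoethyl}phosphonate
Product: 12 (2E)-3-Bic-N-methoxy-N-methylbut-2-enamide
Conditions: NaH, THF, 0 °C → 65 °C
Reagents that add atoms: none
Why: Horner–Wadsworth–Emmons olefination of an α-alkoxy methyl ketone; reversible addition and the size difference between the bridgehead substituent and methyl should favour the E alkene with the carbonyl trans to the bicycle.

Step 8
Reactants: 12 (2E)-3-Bic-N-methoxy-N-methylbut-2-enamide
Product: 14 (3E)-4-Bic-pent-3-en-2-one, via magnesium hemiaminal alkoxide 13 (not isolated)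
Conditions: MeMgBr, THF, −20 → 0 °C; aq. NH4Cl
Reagents that add atoms: methylmagnesium bromide, C[Mg]Br
Why: Weinreb ketone synthesis: the chelated magnesium adduct resists a second addition and gives the methyl enone on work-up; 1,2-addition is expected for a β,β-disubstituted unsaturated amide.

Step 9
Reactants: 14 (3E)-4-Bic-pent-3-en-2-one
Product: 15 (2S,3E)-4-Bic-pent-3-en-2-ol
Conditions: (R)-2-methyl-CBS-oxazaborolidine (20 mol %), catecholborane, toluene, −78 °C; MeOH, then aq. NaOH wash
Reagents that add atoms: none
Why: Corey–Bakshi–Shibata reduction; with the alkenyl group as the large and methyl as the small substituent the (R)-catalyst should deliver hydride to give the (S)-carbinol under reagent control, and catecholborane at low temperature avoids hydroboration of the alkene.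

Step 10
Reactants: 15 (2S,3E)-4-Bic-pent-3-en-2-ol; 16 isobutyryl chloride
Product: 17 (2S,3E)-4-Bic-pent-3-en-2-yl 2-methylpropanoate
Conditions: pyridine, DMAP (cat.), CH2Cl2, 0 °C → rt
Reagents that add atoms: none
Why: DMAP-catalysed acylation of an unhindered secondary allylic alcohol; no stereocentre is touched.

Step 11
Reactants: 17 (2S,3E)-4-Bic-pent-3-en-2-yl 2-methylpropanoate
Product: 20 (3R,4E)-3-Bic-2,2,3-trimethylhex-4-enoic acid, via silyl ketene acetal 18 (not isolated), via trimethylsilyl ester 19 (not isolated)
Conditions: LiN(iPr)2, TMSCl, Et3N, THF, −78 °C → rt, then 60 °C; 1 M HCl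
Reagents that add atoms: none
Why: Ireland–Claisen rearrangement: the silyl ketene acetal (its geometry is irrelevant because both α-substituents are methyl) rearranges through a chair transition state with the carbinol methyl equatorial, so the (S)-carbinol and E-alkene transfer their chirality to C5 and the C1–C5 bond between two quaternary carbons is formed together with a new E alkene. The C5 geometry is that of the target; the descriptor reads R here only because the vinyl group ranks below C1.

Step 12
Reactants: 20 (3R,4E)-3-Bic-2,2,3-trimethylhex-4-enoic acid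
Product: 22 (4R,5E)-4-Bic-3,3,4-trimethylhept-5-en-2-one, via dilithium gem-diolate 21 (not isolated)
Conditions: MeLi (2.5 equiv), Et2O, 0 °C → rt; poured into ice-cold 1 M HCl
Reagents that add atoms: methyllithium, [Li]C
Why: Addition of MeLi to the lithium carboxylate gives a dilithium gem-diolate that cannot add again and collapses to the methyl ketone on inverse acidic quench; the bicyclic bromide is inert to MeLi at this temperature.

Step 13
Reactants: 22 (4R,5E)-4-Bic-3,3,4-trimethylhept-5-en-2-one
Product: 24 (2R)-2-Bic-2,3,3-trimethyl-4-oxopentanal, via ozonide 23 (not isolated)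
Conditions: O3, CH2Cl2, −78 °C; Me2S, −78 °C → rt
Reagents that add atoms: ozone, [O-][O+]=O
Why: Ozonolysis of the only alkene with reductive work-up gives the C4 aldehyde; the ring alkene is hidden in the bromo ether and the quaternary C5 cannot epimerise.

Step 14
Reactants: 24 (2R)-2-Bic-2,3,3-trimethyl-4-oxopentanal
Product: 25 (3S,4R)-3-Bic-4-hydroxy-2,2,3-trimethylcyclopentan-1-one
Conditions: LiN(iPr)2 (1.05 equiv), THF, −78 °C; AcOH, −78 °C
Reagents that add atoms: none
Why: Intramolecular aldol addition: the ketone can enolise only at its methyl group (C3) and the aldehyde has no α-hydrogen, so only the C3–C4 bond can form, in a five-membered closure favoured by the two quaternary carbons in the tether. A lithium ion bridging the enolate oxygen, the aldehyde oxygen and the ether oxygen of the bicycle should place the new hydroxyl cis to C1' (4R), and the cold quench avoids dehydration.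

Step 15
Reactants: 25 (3S,4R)-3-Bic-4-hydroxy-2,2,3-trimethylcyclopentan-1-one
Product: 26 (1R,3R,4S)-4-Bic-4,5,5-trimethylcyclopentane-1,3-diol
Conditions: Me4NBH(OAc)3, MeCN/AcOH, −30 → 0 °C
Reagents that add atoms: none
Why: Evans–Saksena reduction: the C4 hydroxyl exchanges onto boron and delivers hydride intramolecularly to the same face of the C2 carbonyl, which should give the 1,3-anti diol with the C2 hydroxyl trans to the C4 hydroxyl.

Step 16
Reactants: 26 (1R,3R,4S)-4-Bic-4,5,5-trimethylcyclopentane-1,3-diol
Product: 28 (1R,2S,4S)-4-bromo-2-Bic-2,3,3-trimethylcyclopentan-1-ol, via C2 triflate 27 (not isolated)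
Conditions: Tf2O (1.05 equiv), 2,6-lutidine, CH2Cl2, −78 °C; Bu4NBr, −78 °C → rt
Reagents that add atoms: tetrabutylammonium bromide, CCCC[N+](CCCC)(CCCC)CCCC.[Br-]
Why: The C2 hydroxyl lies on the face of the C5 methyl and is far more accessible than the C4 hydroxyl, which is cis to the bicycle and next to C5, so it should be triflated selectively; SN2 displacement by soluble bromide then inverts C2 and places bromine cis to the C4 hydroxyl and C1' (2S). Low temperature and a non-ionising medium are chosen to suppress methyl migration, and the C1' oxygen is tied up in the bridged ether, so it cannot displace the triflate as a free hydroxyl would.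

Step 17
Reactants: 28 (1R,2S,4S)-4-bromo-2-Bic-2,3,3-trimethylcyclopentan-1-ol
Product: 30 (1R,2S,4S)-4-bromo-2-[(1R,3S,4S)-3-bromo-4-chloro-1-hydroxy-4-methylcyclohexyl]-2,3,3-trimethylcyclopentan-1-ol, via cyclic chloroboronate 29 (not isolated)
Conditions: BCl3 (2 equiv, 1 M in CH2Cl2), CH2Cl2, −78 → −20 °C; aq. NaHCO3
Reagents that add atoms: boron trichloride, ClB(Cl)Cl
Why: Lewis-acid ether cleavage with neighbouring-group participation: BCl3 first forms the C4 dichloroborinate, whose boron can reach the ether oxygen; the tertiary C4'–O bond ionises with anti participation of the C5' bromine, and chloride opens the bromonium ion at C4' anti to bromine, that is with overall retention, giving chlorine cis to the C1' oxygen and trans to bromine. Formation of the six-membered chloroboronate of the C4/C1' diol should favour cleavage of C4'–O over C1'–O, and it is hydrolysed on work-up.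

## Compound list

Bic = (1R,3S,4S)-3-bromo-4-methyl-7-oxabicyclo[2.2.1]heptan-1-yl

1 | (S)-lactic acid | C[C@H](O)C(=O)O | starting material
2 | pivalaldehyde (2,2-dimethylpropanal) | CC(C)(C)C=O | starting material
3 | (2S,5S)-2-tert-butyl-5-methyl-1,3-dioxolan-4-one | O=C1O[C@@H](C(C)(C)C)O[C@H]1C | intermediate
4 | (2R,5R)-5-bromo-2-tert-butyl-5-methyl-1,3-dioxolan-4-one (Br trans to tert-butyl) | O=C1O[C@@H](C(C)(C)C)O[C@]1(C)Br | intermediate
5 | (S)-2-tert-butyl-5-methylene-1,3-dioxolan-4-one | O=C1O[C@@H](C(C)(C)C)OC1=C | intermediate
6 | isoprene (2-methylbuta-1,3-diene) | C=CC(C)=C | starting material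
7 | (2S,5R)-2-tert-butyl-8-methyl-1,3-dioxaspiro[4.5]dec-7-en-4-one | O=C1O[C@@H](C(C)(C)C)O[C@@]12CCC(C)=CC2 | intermediate
8 | lithium (2S,5R)-2-tert-butyl-4,8-dimethyl-1,3-dioxaspiro[4.5]dec-7-en-4-olate (C4 epimers) | [Li+].CC1([O-])O[C@@H](C(C)(C)C)O[C@@]12CCC(C)=CC2 | intermediate (not isolated)
9 | (R)-1-(1-hydroxy-4-methylcyclohex-3-en-1-yl)ethan-1-one | CC(=O)[C@@]1(O)CCC(C)=CC1 | intermediate
10 | 1-Bic-ethan-1-one | CC(=O)[C@@]1(O2)CC[C@@]2(C)[C@@H](Br)C1 | intermediate
11 | diethyl {2-[methoxy(methyl)amino]-2-oxoethyl}phosphonate | CCOP(=O)(CC(=O)N(C)OC)OCC | starting material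
12 | (2E)-3-Bic-N-methoxy-N-methylbut-2-enamide | CON(C)C(=O)/C=C(\C)[C@@]1(O2)CC[C@@]2(C)[C@@H](Br)C1 | intermediate
13 | bromomagnesium (3E)-4-Bic-2-[methoxy(methyl)amino]pent-3-en-2-olate | CON(C)C(C)([O-])/C=C(\C)[C@@]1(O2)CC[C@@]2(C)[C@@H](Br)C1.[Mg+2].[Br-] | intermediate (not isolated)
14 | (3E)-4-Bic-pent-3-en-2-one | CC(=O)/C=C(\C)[C@@]1(O2)CC[C@@]2(C)[C@@H](Br)C1 | intermediate
15 | (2S,3E)-4-Bic-pent-3-en-2-ol | C[C@H](O)/C=C(\C)[C@@]1(O2)CC[C@@]2(C)[C@@H](Br)C1 | intermediate
16 | isobutyryl chloride (2-methylpropanoyl chloride) | CC(C)C(Cl)=O | starting material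
17 | (2S,3E)-4-Bic-pent-3-en-2-yl 2-methylpropanoate | CC(C)C(=O)O[C@@H](C)/C=C(\C)[C@@]1(O2)CC[C@@]2(C)[C@@H](Br)C1 | intermediate
18 | [(1-{[(2S,3E)-4-Bic-pent-3-en-2-yl]oxy}-2-methylprop-1-en-1-yl)oxy]trimethylsilane | CC(C)=C(O[Si](C)(C)C)O[C@@H](C)/C=C(\C)[C@@]1(O2)CC[C@@]2(C)[C@@H](Br)C1 | intermediate (not isolated)
19 | trimethylsilyl (3R,4E)-3-Bic-2,2,3-trimethylhex-4-enoate | C/C=C/[C@](C)(C(C)(C)C(=O)O[Si](C)(C)C)[C@@]1(O2)CC[C@@]2(C)[C@@H](Br)C1 | intermediate (not isolated)
20 | (3R,4E)-3-Bic-2,2,3-trimethylhex-4-enoic acid | C/C=C/[C@](C)(C(C)(C)C(=O)O)[C@@]1(O2)CC[C@@]2(C)[C@@H](Br)C1 | intermediate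
21 | dilithium (4R,5E)-4-Bic-3,3,4-trimethylhept-5-ene-2,2-diolate | C/C=C/[C@](C)(C(C)(C)C(C)([O-])[O-])[C@@]1(O2)CC[C@@]2(C)[C@@H](Br)C1.[Li+].[Li+] | intermediate (not isolated)
22 | (4R,5E)-4-Bic-3,3,4-trimethylhept-5-en-2-one | C/C=C/[C@](C)(C(C)(C)C(C)=O)[C@@]1(O2)CC[C@@]2(C)[C@@H](Br)C1 | intermediate
23 | (4R)-4-Bic-3,3-dimethyl-4-(5-methyl-1,2,4-trioxolan-3-yl)pentan-2-one (trioxolane epimers) | CC1OOC(O1)[C@](C)(C(C)(C)C(C)=O)[C@@]1(O2)CC[C@@]2(C)[C@@H](Br)C1 | intermediate (not isolated)
24 | (2R)-2-Bic-2,3,3-trimethyl-4-oxopentanal | O=C[C@](C)(C(C)(C)C(C)=O)[C@@]1(O2)CC[C@@]2(C)[C@@H](Br)C1 | intermediate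
25 | (3S,4R)-3-Bic-4-hydroxy-2,2,3-trimethylcyclopentan-1-one | CC1(C)C(=O)C[C@@H](O)[C@@]1(C)[C@@]1(O2)CC[C@@]2(C)[C@@H](Br)C1 | intermediate
26 | (1R,3R,4S)-4-Bic-4,5,5-trimethylcyclopentane-1,3-diol | CC1(C)[C@H](O)C[C@@H](O)[C@@]1(C)[C@@]1(O2)CC[C@@]2(C)[C@@H](Br)C1 | intermediate
27 | (1R,3R,4S)-4-Bic-3-hydroxy-4,5,5-trimethylcyclopentyl trifluoromethanesulfonate | CC1(C)[C@H](OS(=O)(=O)C(F)(F)F)C[C@@H](O)[C@@]1(C)[C@@]1(O2)CC[C@@]2(C)[C@@H](Br)C1 | intermediate (not isolated)
28 | (1R,2S,4S)-4-bromo-2-Bic-2,3,3-trimethylcyclopentan-1-ol | CC1(C)[C@@H](Br)C[C@@H](O)[C@@]1(C)[C@@]1(O2)CC[C@@]2(C)[C@@H](Br)C1 | intermediate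
29 | cyclic chloroboronate of 30 (2-chloro-1,3,2-dioxaborinane spanning O–C4 and O–C1') | CC1(C)[C@@H](Br)C[C@H]2OB(Cl)O[C@@]3(CC[C@](C)(Cl)[C@@H](Br)C3)[C@@]12C | intermediate (not isolated)
30 | (1R,2S,4S)-4-bromo-2-[(1R,3S,4S)-3-bromo-4-chloro-1-hydroxy-4-methylcyclohexyl]-2,3,3-trimethylcyclopentan-1-ol | CC1(C)[C@@H](Br)C[C@@H](O)[C@@]1(C)[C@@]1(O)CC[C@](C)(Cl)[C@@H](Br)C1 | target

## Step count and least certain steps

Total step count: 17. Longest linear sequence: 17 steps (1 → 30; 13 steps after cycloadduct 7); 2, 6, 11 and 16 enter as purchased materials.

Step 4 (key step). Most likely to go wrong: incomplete para regioselectivity and radical polymerisation of the dienophile at the temperature a simple diene needs; any opening of the acetal would also erode facial control. The methyl group is only a modest regiochemical director. Fallback, from 5 back to 7: cycloaddition of 5 with 2-(trimethylsilyloxy)buta-1,3-diene (toluene, 50 °C), whose oxygen substituent directs para much more strongly and raises diene reactivity, would give (2S,5R)-2-tert-butyl-8-(trimethylsilyloxy)-1,3-dioxaspiro[4.5]dec-7-en-4-one F1 with the enol ether double bond fixed at C4'=C5'. Fluoride-catalysed exchange with C4F9SO2F (Bu4NF cat., THF) would convert it, without moving the double bond, into (2S,5R)-2-tert-butyl-4-oxo-1,3-dioxaspiro[4.5]dec-7-en-8-yl nonafluorobutane-1-sulfonate F2. Negishi coupling with MeZnCl and Pd(PPh3)4 (zerovalent palladium, THF) would install the C4' methyl and give 7.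

Step 7. Most likely to go wrong: slow or incomplete olefination of a ketone flanked by a fully substituted carbon, with competing enolisation and loss of E selectivity. Fallback, from 10 back to 14: addition of the small nucleophile CH3C≡CMgBr (THF, 0 °C) would give 2-Bic-pent-3-yn-2-ol F3 (both carbinol epimers usable). A Meyer–Schuster rearrangement (Ph3PAuNTf2 cat., MeOH, toluene, rt) would shift the oxygen to the alkyne terminus and give enone 14 directly, the E isomer being the thermodynamically favoured one.

Step 11. Most likely to go wrong: the sigmatropic step may not overcome the congestion of joining two quaternary carbons next to C1', so that ester cleavage or decomposition of the ketene acetal takes over on prolonged heating; leakage through a boat transition state would erode the chirality transfer. Fallback, from 15 back to 20: a Johnson–Claisen rearrangement with MeC(OMe)3 (EtCO2H cat., xylene, 140 °C) forms only one quaternary carbon in the pericyclic step and uses the same chair-like transfer; it would give methyl (3S,4E)-3-Bic-3-methylhex-4-enoate F4. Two successive enolate methylations (LiN(iPr)2, MeI, THF, −78 → 0 °C) would give methyl (3R,4E)-3-Bic-2,3-dimethylhex-4-enoate F5 (C2 epimers) and then methyl (3R,4E)-3-Bic-2,2,3-trimethylhex-4-enoate F6. SN2 demethylation (LiI, pyridine, reflux) would give acid 20.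

Step 14. Most likely to go wrong: poor facial control at C4 if lithium chelation to the ether oxygen is weak (hydroxyl ending cis to the C5 methyl), and E1cB dehydration or retro-aldol cleavage on warming. Fallback, from 22 back to 25: selective α-bromination of the methyl ketone with pyrrolidone hydrotribromide (THF, rt), which spares alkenes, would give (4R,5E)-1-bromo-4-Bic-3,3,4-trimethylhept-5-en-2-one F7. Lemieux–Johnson cleavage of the propenyl group (K2OsO4·2H2O cat., NaIO4, 2,6-lutidine, dioxane/H2O) would give (2R)-5-bromo-2-Bic-2,3,3-trimethyl-4-oxopentanal F8. SmI2 (divalent samarium, THF, −78 °C) would then generate a trivalent samarium enolate under neutral reducing conditions; it should close the ring in a Reformatsky-type addition through a tight chelate of samarium with the enolate, aldehyde and ether oxygens to give 25.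

Step 16. Most likely to go wrong: ionisation of the neopentyl triflate with methyl migration or elimination instead of substitution, slow approach of bromide to the hindered face, triflation of both hydroxyls, and participation of the bridging ether oxygen. Fallback, from 25 back to 28: condensation with N2H4·H2O (EtOH, AcOH cat.) would give (3S,4R)-3-Bic-4-hydroxy-2,2,3-trimethylcyclopentan-1-one hydrazone F9. Barton-type oxidation with NBS and pyridine (CH2Cl2, 0 °C) would give the vinyl bromide (1R,5S)-3-bromo-5-Bic-4,4,5-trimethylcyclopent-2-en-1-ol F10 with loss of N2. Diimide (2-nitrobenzenesulfonohydrazide, Et3N, CH2Cl2, rt), which does not cleave C–Br bonds, would add two hydrogens syn from the ring face opposite to the bicycle and so push the C2 bromine to the face of C1' and the C4 hydroxyl, giving 28 with no substitution at the neopentyl carbon.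

Step 17. Most likely to go wrong: cleavage of C1'–O instead of C4'–O followed by fragmentation or rearrangement of the congested cation, proton loss from the bromonium ion, or re-closure of the chlorohydrin to the ether during work-up. Fallback, from 28 back to 30: acylative ether cleavage with AcCl and ZnCl2 (cat., CH2Cl2, 0 °C) would acetylate the C4 hydroxyl, activate the ether oxygen as an acyloxonium ion and deliver chloride to C4' through the same bromonium relay. It would give (1R,2S,4S)-2-[(1R,3S,4S)-1-acetoxy-3-bromo-4-chloro-4-methylcyclohexyl]-4-bromo-2,3,3-trimethylcyclopentyl acetate F11, in which the tertiary oxygen is capped and cannot re-close and the electron-poor C4 ester disfavours ionisation at C1'. Reductive removal of both acetates with iBu2AlH (CH2Cl2, −78 °C) would give 30.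

## Further compounds

F1 | step 4 | (2S,5R)-2-tert-butyl-8-(trimethylsilyloxy)-1,3-dioxaspiro[4.5]dec-7-en-4-one | O=C1O[C@@H](C(C)(C)C)O[C@@]12CCC(O[Si](C)(C)C)=CC2
F2 | step 4 | (2S,5R)-2-tert-butyl-4-oxo-1,3-dioxaspiro[4.5]dec-7-en-8-yl nonafluorobutane-1-sulfonate | O=C1O[C@@H](C(C)(C)C)O[C@@]12CCC(OS(=O)(=O)C(F)(F)C(F)(F)C(F)(F)C(F)(F)F)=CC2
F3 | step 7 | 2-[(1R,3S,4S)-3-bromo-4-methyl-7-oxabicyclo[2.2.1]heptan-1-yl]pent-3-yn-2-ol (carbinol epimers) | CC#CC(C)(O)[C@@]1(O2)CC[C@@]2(C)[C@@H](Br)C1
F4 | step 11 | methyl (3S,4E)-3-[(1R,3S,4S)-3-bromo-4-methyl-7-oxabicyclo[2.2.1]heptan-1-yl]-3-methylhex-4-enoate | C/C=C/[C@](C)(CC(=O)OC)[C@@]1(O2)CC[C@@]2(C)[C@@H](Br)C1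
F5 | step 11 | methyl (3R,4E)-3-[(1R,3S,4S)-3-bromo-4-methyl-7-oxabicyclo[2.2.1]heptan-1-yl]-2,3-dimethylhex-4-enoate (C2 epimers) | C/C=C/[C@](C)(C(C)C(=O)OC)[C@@]1(O2)CC[C@@]2(C)[C@@H](Br)C1
F6 | step 11 | methyl (3R,4E)-3-[(1R,3S,4S)-3-bromo-4-methyl-7-oxabicyclo[2.2.1]heptan-1-yl]-2,2,3-trimethylhex-4-enoate | C/C=C/[C@](C)(C(C)(C)C(=O)OC)[C@@]1(O2)CC[C@@]2(C)[C@@H](Br)C1
F7 | step 14 | (4R,5E)-1-bromo-4-[(1R,3S,4S)-3-bromo-4-methyl-7-oxabicyclo[2.2.1]heptan-1-yl]-3,3,4-trimethylhept-5-en-2-one | C/C=C/[C@](C)(C(C)(C)C(=O)CBr)[C@@]1(O2)CC[C@@]2(C)[C@@H](Br)C1
F8 | step 14 | (2R)-5-bromo-2-[(1R,3S,4S)-3-bromo-4-methyl-7-oxabicyclo[2.2.1]heptan-1-yl]-2,3,3-trimethyl-4-oxopentanal | O=C[C@](C)(C(C)(C)C(=O)CBr)[C@@]1(O2)CC[C@@]2(C)[C@@H](Br)C1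
F9 | step 16 | (3S,4R)-3-[(1R,3S,4S)-3-bromo-4-methyl-7-oxabicyclo[2.2.1]heptan-1-yl]-4-hydroxy-2,2,3-trimethylcyclopentan-1-one hydrazone | CC1(C)C(=NN)C[C@@H](O)[C@@]1(C)[C@@]1(O2)CC[C@@]2(C)[C@@H](Br)C1
F10 | step 16 | (1R,5S)-3-bromo-5-[(1R,3S,4S)-3-bromo-4-methyl-7-oxabicyclo[2.2.1]heptan-1-yl]-4,4,5-trimethylcyclopent-2-en-1-ol | CC1(C)C(Br)=C[C@@H](O)[C@@]1(C)[C@@]1(O2)CC[C@@]2(C)[C@@H](Br)C1
F11 | step 17 | (1R,2S,4S)-2-[(1R,3S,4S)-1-acetoxy-3-bromo-4-chloro-4-methylcyclohexyl]-4-bromo-2,3,3-trimethylcyclopentyl acetate | CC1(C)[C@@H](Br)C[C@@H](OC(C)=O)[C@@]1(C)[C@@]1(OC(C)=O)CC[C@](C)(Cl)[C@@H](Br)C1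
A1 | alternative 1 | triethyl{[8-(1,2,4,4-tetramethylcyclobut-2-en-1-yl)-1,4-dioxaspiro[4.5]decan-8-yl]oxy}silane (ring carbon C5 configured as in the target) | CC1=CC(C)(C)[C@]1(C)C1(O[Si](CC)(CC)CC)CCC2(CC1)OCCO2
A2 | alternative 1 | 4-hydroxy-2,3,3-trimethyl-2-[8-(triethylsilyloxy)-1,4-dioxaspiro[4.5]decan-8-yl]cyclopentan-1-one (hydroxyl trans to the C5 ring substituent) | CC1(C)[C@H](O)CC(=O)[C@@]1(C)C1(O[Si](CC)(CC)CC)CCC2(CC1)OCCO2
A3 | alternative 2 | tert-butyl [(3R)-2-(1,4-dioxaspiro[4.5]decan-8-ylidene)-6-methylhept-5-en-3-yl] carbonate | CC(C)=CC[C@@H](OC(=O)OC(C)(C)C)C(C)=C1CCC2(CC1)OCCO2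
A4 | alternative 2 | bromocyclopentane fused to a spiro six-membered cyclic carbonate with the ketal intact (C2, C4 and C5 as in the target) | CC1(C)[C@@H](Br)C[C@H]2OC(=O)OC3(CCC4(CC3)OCCO4)[C@@]12C
A5 | alternative 3 | (1R,2S,4S)-4-bromo-2-[(4R)-4-hydroxy-7-methylocta-1,7-dien-4-yl]-2,3,3-trimethylcyclopentan-1-ol | CC1(C)[C@@H](Br)C[C@@H](O)[C@@]1(C)[C@](O)(CC=C)CCC(C)=C
A6 | alternative 3 | (1R,2S,4S)-4-bromo-2-[(1R)-1-hydroxy-4-methylcyclohex-3-en-1-yl]-2,3,3-trimethylcyclopentan-1-ol | CC1(C)[C@@H](Br)C[C@@H](O)[C@@]1(C)[C@@]1(O)CCC(C)=CC1
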